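(All runs are simulated for an exercise; scatter was added.)

| flask | starting material | reagent | remark | time |
|---|---|---|---|---|
| alpha | 13 mM | 36 mM | run made earlier |  |
| gamma | 30 mM | 36 mM | run made earlier |  |
| eta | 20 mM | 54 mM | run made earlier |  |
| flask | 20 mM | 36.0 mM |  | 6.0 h |

| run | time / h | starting material / % | single product / % | double product / % |
|---|---|---|---|---|
| alpha | 0.500 | 0 | 92 | 10 |
| alpha | 1.00 | 1 | 86 | 10 |
| alpha | 2.00 | 0 | 81 | 21 |
| alpha | 4.00 | 1 | 63 | 35 |
| alpha | 8.00 | 0 | 46 | 52 |
| gamma | 1.33 | 0 | 98 | 3 |
| gamma | 3.00 | 1 | 95 | 4 |
| gamma | 4.00 | 2 | 96 | 5 |
| gamma | 6.00 | 0 | 99 | 5 |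
| gamma | 8.00 | 5 | 95 | 9 |
| eta | 0.500 | 0 | 94 | 6 |
| eta | 1.00 | 0 | 85 | 9 |
| eta | 2.00 | 0 | 82 | 18 |
| eta | 4.00 | 0 | 65 | 35 |
| eta | 8.00 | 0 | 51 | 48 |

(standard deviation of a reading: 1.5 percentage points)

- amounts and yields of single product count crystals too
- given per volume of solution although it is solid: crystals
- steps that have been proposed: starting material + reagent -> single product; reagent + single product <-> double product; crystals <-> single product

- starting material at 6.0 h, in percent of the starting material charged
- single product at 6.0 h, in percent of the starting material charged
- double product at 6.0 h, in percent of the starting material charged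

The easy step came first: starting material read 0 % at the first eta reading, 0.500 h. I therefore counted in charges of starting material. Each charge takes one of reagent, and what remains is spare: 1.70 in eta, 1.77 in alpha and 0.800 in this flask.

I then followed the fraction of spare reagent left. Its fractional loss per hour read 0.0576 h⁻¹ from eta at 4.00 h; I called this the spare-reagent decay constant, a pseudo-first-order constant. Alpha read 0.0551 h⁻¹ at the same time, although both its charges differ from eta's.

This flask should therefore start at 0.0461 h⁻¹ in charges of double product. Shrinking spare reagent slows that by a factor of 0.708 at 6.0 h, and that same factor is the fraction left. Eta's last reading shows a second slowing: its average constant falls to 0.0415 h⁻¹, a factor of 0.720, which suggests a way back. With that lower constant the fraction left is 0.780. My reckoning thus gave 23.4 % double product with the first constant and 17.6 % with the lower one.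

The forecast gave 0 % starting material, 78 % single product (73 % to 83 %) and 22 % double product (17 % to 27 %), with the rate “falling as reagent is used”. Its double product stood under my first figure.

The flask gave 0 % starting material, 80.0 % single product and 20.0 % double product, so the fraction of spare reagent left was 0.750, above 0.708 and below 0.780. At 6.00 h, dissolved single product in the flask was made 1.00 times as fast as it was used up, going into crystals counted as use, while crystals held 73.5 % of the charge. The forecast stood right; the computed single product moved by 5 points at a reagent charge of 31.9 mM or 40.0 mM.

    starting material + reagent → single product (k = 0.169 M⁻¹ s⁻¹)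
    reagent + single product ⇌ double product (K = 409 M⁻¹, k = 0.0155 M⁻¹ s⁻¹)
    crystals ⇌ single product, rate k3*(cs3 - [single product]) while solid is left; crystals form when [single product] > cs3 (solubility = 1.30 mM, k = 0.767 s⁻¹)

In the neighbour flask with 61 mM of reagent, 2.05 charges were spare, and 0.0576 h⁻¹ over 6.0 h left 0.708 of them, which gave 59.9 % double product. The computed neighbour held 50.9 %, a fraction left of 0.752, close to this flask's.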